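**Strategy.** In the saturated ring (C1'–C6') the ylidene carbon C6' lies between the gem-dimethyl carbon C1' and the C5' methyl stereocentre: this is the skeleton of (S)-citronellal, whose α-carbon is C6', whose carbonyl carbon is C7' and whose isopropylidene carbon is C1'. The route rests on closing C6'–C1' by a biomimetic cation–olefin cyclisation of citronellal enol acetate, which builds ring and quaternary carbon in one operation from an acyclic chiral-pool precursor. Enol triflates of the resulting aldehyde and of α-cyclocitral then define both exocyclic (retro) double bonds; Suzuki couplings with one shared trienyl boronate (from alkyne carboalumination) and two Wittig reactions complete the C40 polyene.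

Key step: step 2

Assumption: locants follow carotenoid numbering (C1–C20 for the half with the cyclohexene ring, C1'–C20' for the half with the saturated ring); (S)-citronellal, racemic α-cyclocitral and (E)-pent-2-en-4-yn-1-ol are taken as catalogue chemicals, and all polyenes are handled under argon with exclusion of light and acid.

Step 1
Reactants: 1 (S)-citronellal
Product: 2 (3S)-3,7-dimethylocta-1,6-dien-1-yl acetate (E/Z mixture, used as such; E isomer drawn)
Conditions: Ac2O, KOAc, Et3N, 120 °C
Reagents that add atoms: acetic anhydride CC(=O)OC(C)=O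
Why: Acetate-mediated enolisation and O-acylation (enol acetate formation from an enolisable aldehyde) masks the carbonyl and turns C6' into a π-nucleophile; the C5' centre is β to the carbonyl and is not epimerised, and no new stereocentre is formed.

Step 2
Reactants: 2 (3S)-3,7-dimethylocta-1,6-dien-1-yl acetate
Product: 5 (1R,6S)-2,2,6-trimethylcyclohexane-1-carbaldehyde, via tertiary carbocation 3 (not isolated), via acyloxycarbenium ion 4 (not isolated)
Conditions: 85% H3PO4, toluene, 90–100 °C; aqueous work-up
Reagents that add atoms: water O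
Why: Markovnikov protonation of the trisubstituted olefin gives the tertiary cation 3 at C1', which is attacked by the β-carbon of the enol acetate (C6') to form the C6'–C1' bond and the acyloxycarbenium ion 4; water in the acid adds to the carbenium carbon of 4 and the resulting hemiacylal collapses to the aldehyde and acetic acid. The closest known reaction type is the Brønsted-acid cation–olefin (terpene-type) cyclisation terminated by an enol ester, a known reactivity of citronellal enol acetate. The six-membered ring closes through a chair-like transition state in which the enol acetate double bond is exocyclic to the new ring (C6' enters the ring, C7' stays outside) and the cationic carbon C1' lies inside it. The new C6' stereocentre is placed trans to the C5' methyl by the existing centre (both groups equatorial in the chair, and the trans aldehyde is also the thermodynamic epimer under the acidic conditions); this centre is erased on purpose in step 3, whereas C5' (S), taken from citronellal, is not touched because it never becomes cationic or enolisable. The step needs C-alkylation at C6' instead of the carbonyl-ene closure to isopulegol-type products and six- instead of seven-ring closure: the first is secured by the enol acetate mask, the second by the polarisation of the enol acetate towards its β-carbon and by the tertiary cation.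

Step 3
Reactants: 5 (1R,6S)-2,2,6-trimethylcyclohexane-1-carbaldehyde
Product: 7 (E)-[(6S)-2,2,6-trimethylcyclohexylidene]methyl trifluoromethanesulfonate, via potassium enolate 6 (not isolated)
Conditions: KN(SiMe3)2, THF, −78 °C; PhNTf2, −78 °C to rt; cold 0.5 M HCl wash
Reagents that add atoms: N-phenylbis(trifluoromethanesulfonimide) O=S(=O)(N(c1ccccc1)S(=O)(=O)C(F)(F)F)C(F)(F)F
Why: Irreversible deprotonation of the single α-hydrogen and O-sulfonylation (enol triflate formation from an α-branched aldehyde) convert C6' into the ylidene carbon; the enolate oxygen should sit syn to the CH(CH3) carbon C5' and anti to the quaternary C1' to avoid allylic 1,3-strain (the C5' methyl turns axial), which gives the E geometry needed for the 6' double bond, and C5' itself is not acidic.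

Step 4
Reactants: 8 (E)-pent-2-en-4-yn-1-ol; 9 ethyl 2-(triphenylphosphoranylidene)propanoate
Product: 11 ethyl (2E,4E)-2-methylhepta-2,4-dien-6-ynoate, via (E)-pent-2-en-4-ynal 10 (not isolated)
Conditions: MnO2 (excess), CH2Cl2, rt
Reagents that add atoms: none
Why: Tandem oxidation–Wittig reaction, in which MnO2 oxidises the allylic alcohol to the volatile enynal 10 that is trapped in situ by the stabilised ylide with high E selectivity for the trisubstituted double bond (the later C12=C13 and C12'=C13' bonds).

Step 5
Reactants: 11 ethyl (2E,4E)-2-methylhepta-2,4-dien-6-ynoate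
Product: 12 (2E,4E)-2-methylhepta-2,4-dien-6-yn-1-ol
Conditions: i-Bu2AlH, CH2Cl2, −78 °C; aq. potassium sodium tartrate
Reagents that add atoms: none
Why: 1,2-Reduction of the conjugated ester by i-Bu2AlH at low temperature should give the allylic alcohol without touching the terminal alkyne or the diene.

Step 6
Reactants: 12 (2E,4E)-2-methylhepta-2,4-dien-6-yn-1-ol
Product: 14 (2E,4E,6E)-2,6-dimethyl-7-(4,4,5,5-tetramethyl-1,3,2-dioxaborolan-2-yl)hepta-2,4,6-trien-1-ol, via alkenylalane 13 (not isolated)
Conditions: AlMe3 (3 equiv), Cp2ZrCl2 (20 mol%), CH2Cl2, 0 °C to rt; volatiles removed in vacuo; MeOBpin (3 equiv), THF, 0 °C to rt; aq. potassium sodium tartrate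
Reagents that add atoms: trimethylaluminium C[Al](C)C; 2-methoxy-4,4,5,5-tetramethyl-1,3,2-dioxaborolane COB1OC(C)(C)C(C)(C)O1
Why: Negishi zirconium-catalysed syn-carboalumination of the terminal alkyne (after formation of the aluminium alkoxide) delivers the methyl group to C9 and aluminium to C8 with E geometry, and aluminium-to-boron transmetalation of the alkenylalane 13 with the alkoxy pinacolborane proceeds with retention, so that one isolable, chromatographable boronate is made once and serves both halves of the target.

Step 7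
Reactants: 14 (2E,4E,6E)-2,6-dimethyl-7-(4,4,5,5-tetramethyl-1,3,2-dioxaborolan-2-yl)hepta-2,4,6-trien-1-ol; 7 (E)-[(6S)-2,2,6-trimethylcyclohexylidene]methyl trifluoromethanesulfonate
Product: 15 (2E,4E,6E,8E)-2,6-dimethyl-8-[(6S)-2,2,6-trimethylcyclohexylidene]octa-2,4,6-trien-1-ol
Conditions: Pd(PPh3)4 (5 mol%), K3PO4 (3 M aq.), THF, 40 °C, dark
Reagents that add atoms: none
Why: Suzuki–Miyaura coupling of the alkenyl boronate with the enol triflate under zerovalent palladium catalysis proceeds with retention at both sp2 carbons, so the C6'=C7' and C8'=C9' geometries are carried over from 7 and 14; the triflate carbon is an unhindered CH terminus, and the mild phosphate base does not disturb C5'.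

Step 8
Reactants: 15 (2E,4E,6E,8E)-2,6-dimethyl-8-[(6S)-2,2,6-trimethylcyclohexylidene]octa-2,4,6-trien-1-ol
Product: 16 (2E,4E,6E,8E)-2,6-dimethyl-8-[(6S)-2,2,6-trimethylcyclohexylidene]octa-2,4,6-trienal
Conditions: MnO2, CH2Cl2, rt, dark
Reagents that add atoms: none
Why: Selective MnO2 oxidation of the polyenylic primary alcohol to the aldehyde under neutral conditions.

Step 9
Reactants: 16 (2E,4E,6E,8E)-2,6-dimethyl-8-[(6S)-2,2,6-trimethylcyclohexylidene]octa-2,4,6-trienal; 17 (triphenylphosphoranylidene)acetaldehyde
Product: 18 (2E,4E,6E,8E,10E)-4,8-dimethyl-10-[(6S)-2,2,6-trimethylcyclohexylidene]deca-2,4,6,8-tetraenal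
Conditions: toluene, 70 °C
Reagents that add atoms: none
Why: Wittig two-carbon homologation with the stabilised formylmethylene ylide should give the E enal (C14'=C15') under neutral conditions in which the allylic C5'–H is not deprotonated.

Step 10
Reactants: 19 α-cyclocitral (2,6,6-trimethylcyclohex-2-ene-1-carbaldehyde, racemic)
Product: 21 (E)-(2,6,6-trimethylcyclohex-2-en-1-ylidene)methyl trifluoromethanesulfonate, via potassium dienolate 20 (not isolated)
Conditions: KN(SiMe3)2, THF, −78 °C; PhNTf2, −78 °C to rt; cold 0.5 M HCl wash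
Reagents that add atoms: N-phenylbis(trifluoromethanesulfonimide) O=S(=O)(N(c1ccccc1)S(=O)(=O)C(F)(F)F)C(F)(F)F
Why: Deprotonation of the doubly activated α-hydrogen (C6) gives the cross-conjugated dienolate whose O-triflation (enol triflate formation) installs C4=C5 and the exocyclic C6=C7 bond of the retro end at once; the isomer with OTf syn to C1 is required, and any Z isomer is carried along because this geometry comes under thermodynamic control in steps 12 and 13.

Step 11
Reactants: 14 (2E,4E,6E)-2,6-dimethyl-7-(4,4,5,5-tetramethyl-1,3,2-dioxaborolan-2-yl)hepta-2,4,6-trien-1-ol; 21 (E)-(2,6,6-trimethylcyclohex-2-en-1-ylidene)methyl trifluoromethanesulfonate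
Product: 22 (2E,4E,6E,8E)-2,6-dimethyl-8-(2,6,6-trimethylcyclohex-2-en-1-ylidene)octa-2,4,6-trien-1-ol
Conditions: Pd(PPh3)4 (5 mol%), K3PO4 (3 M aq.), THF, 40 °C, dark
Reagents that add atoms: none
Why: The same Suzuki–Miyaura coupling as in step 7, here with the dienyl triflate, joins C7 to C8 with retention of the C6=C7 and C8=C9 geometries.

Step 12
Reactants: 22 (2E,4E,6E,8E)-2,6-dimethyl-8-(2,6,6-trimethylcyclohex-2-en-1-ylidene)octa-2,4,6-trien-1-ol
Product: 23 [(2E,4E,6E,8E)-2,6-dimethyl-8-(2,6,6-trimethylcyclohex-2-en-1-ylidene)octa-2,4,6-trien-1-yl]triphenylphosphonium bromide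
Conditions: PPh3·HBr, MeOH, 0 °C to rt
Reagents that add atoms: triphenylphosphine hydrobromide Br.c1ccc(cc1)P(c1ccccc1)c1ccccc1
Why: Acid-mediated substitution of the polyenylic alcohol by PPh3 (the classical preparation of polyenyl Wittig salts), in which the delocalised cation should be captured at the unhindered primary terminus C14, the position that keeps the polyene fully conjugated.

Step 13
Reactants: 23 [(2E,4E,6E,8E)-2,6-dimethyl-8-(2,6,6-trimethylcyclohex-2-en-1-ylidene)octa-2,4,6-trien-1-yl]triphenylphosphonium bromide; 18 (2E,4E,6E,8E,10E)-4,8-dimethyl-10-[(6S)-2,2,6-trimethylcyclohexylidene]deca-2,4,6,8-tetraenal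
Product: 26 (5'S,6E,6'E)-4,5'-retro-β,β-carotene (all-E chain; CNP0257724.1), via phosphorus ylide 24 (not isolated), via 14Z isomer 25 (not isolated)
Conditions: NaN(SiMe3)2, THF, −78 to 0 °C; 18, −78 °C to rt; then heptane, reflux, dark; crystallisation
Reagents that add atoms: none
Why: Wittig olefination of the conjugated ylide 24 with the enal forms C14=C15 as an E/Z mixture, and heating should convert the 14Z isomer 25 and any 6Z material into the all-E, 6E,6'E hydrocarbon, expected to be the most stable isomer (as in known retro-carotenoids) and purified by crystallisation; no stereocentre is formed and C5' is untouched.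

**Compound list**

1 | (S)-citronellal | O=CC[C@@H](C)CCC=C(C)C | starting material
2 | (3S)-3,7-dimethylocta-1,6-dien-1-yl acetate (E/Z mixture, E drawn) | CC(=O)O/C=C/[C@@H](C)CCC=C(C)C | intermediate
3 | tertiary carbocation from protonation of 2 | CC(=O)O/C=C/[C@@H](C)CCC[C+](C)C | intermediate
4 | cyclised acyloxycarbenium ion | CC(=O)[O+]=C[C@@H]1[C@@H](C)CCCC1(C)C | intermediate
5 | (1R,6S)-2,2,6-trimethylcyclohexane-1-carbaldehyde | O=C[C@@H]1[C@@H](C)CCCC1(C)C | intermediate
6 | potassium (E)-[(6S)-2,2,6-trimethylcyclohexylidene]methanolate | [K+].[O-]/C=C1\[C@@H](C)CCCC1(C)C | intermediate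
7 | (E)-[(6S)-2,2,6-trimethylcyclohexylidene]methyl trifluoromethanesulfonate | FC(F)(F)S(=O)(=O)O/C=C1\[C@@H](C)CCCC1(C)C | intermediate
8 | (E)-pent-2-en-4-yn-1-ol | C#C/C=C/CO | starting material
9 | ethyl 2-(triphenylphosphoranylidene)propanoate | CCOC(=O)C(C)=P(c1ccccc1)(c1ccccc1)c1ccccc1 | starting material
10 | (E)-pent-2-en-4-ynal | C#C/C=C/C=O | intermediate
11 | ethyl (2E,4E)-2-methylhepta-2,4-dien-6-ynoate | C#C/C=C/C=C(\C)C(=O)OCC | intermediate
12 | (2E,4E)-2-methylhepta-2,4-dien-6-yn-1-ol | C#C/C=C/C=C(\C)CO | intermediate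
13 | [(1E,3E,5E)-7-(dimethylalumanyloxy)-2,6-dimethylhepta-1,3,5-trien-1-yl]dimethylalumane | C[Al](C)/C=C(\C)/C=C/C=C(\C)CO[Al](C)C | intermediate
14 | (2E,4E,6E)-2,6-dimethyl-7-(4,4,5,5-tetramethyl-1,3,2-dioxaborolan-2-yl)hepta-2,4,6-trien-1-ol | OC/C(C)=C/C=C/C(C)=C/B1OC(C)(C)C(C)(C)O1 | intermediate
15 | (2E,4E,6E,8E)-2,6-dimethyl-8-[(6S)-2,2,6-trimethylcyclohexylidene]octa-2,4,6-trien-1-ol | OC/C(C)=C/C=C/C(C)=C/C=C1\[C@@H](C)CCCC1(C)C | intermediate
16 | (2E,4E,6E,8E)-2,6-dimethyl-8-[(6S)-2,2,6-trimethylcyclohexylidene]octa-2,4,6-trienal | O=C/C(C)=C/C=C/C(C)=C/C=C1\[C@@H](C)CCCC1(C)C | intermediate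
17 | (triphenylphosphoranylidene)acetaldehyde | O=CC=P(c1ccccc1)(c1ccccc1)c1ccccc1 | starting material
18 | (2E,4E,6E,8E,10E)-4,8-dimethyl-10-[(6S)-2,2,6-trimethylcyclohexylidene]deca-2,4,6,8-tetraenal | O=C/C=C/C(C)=C/C=C/C(C)=C/C=C1\[C@@H](C)CCCC1(C)C | intermediate
19 | α-cyclocitral (2,6,6-trimethylcyclohex-2-ene-1-carbaldehyde, racemic) | CC1=CCCC(C)(C)C1C=O | starting material
20 | potassium (E)-(2,6,6-trimethylcyclohex-2-en-1-ylidene)methanolate | [K+].CC1=CCCC(C)(C)\C1=C/[O-] | intermediate
21 | (E)-(2,6,6-trimethylcyclohex-2-en-1-ylidene)methyl trifluoromethanesulfonate | CC1=CCCC(C)(C)\C1=C/OS(=O)(=O)C(F)(F)F | intermediate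
22 | (2E,4E,6E,8E)-2,6-dimethyl-8-(2,6,6-trimethylcyclohex-2-en-1-ylidene)octa-2,4,6-trien-1-ol | CC1=CCCC(C)(C)\C1=C/C=C(C)/C=C/C=C(C)/CO | intermediate
23 | [(2E,4E,6E,8E)-2,6-dimethyl-8-(2,6,6-trimethylcyclohex-2-en-1-ylidene)octa-2,4,6-trien-1-yl]triphenylphosphonium bromide | CC1=CCCC(C)(C)\C1=C/C=C(C)/C=C/C=C(C)/C[P+](c1ccccc1)(c1ccccc1)c1ccccc1.[Br-] | intermediate
24 | phosphorus ylide of 23 | CC1=CCCC(C)(C)\C1=C/C=C(C)/C=C/C=C(C)/C=P(c1ccccc1)(c1ccccc1)c1ccccc1 | intermediate
25 | (5'S,14Z)-4,5'-retro-β,β-carotene (14Z isomer of 26) | CC1=CCCC(C)(C)\C1=C/C=C(C)/C=C/C=C(C)/C=C\C=C\C(C)=C\C=C\C(C)=C\C=C1/[C@@H](C)CCCC1(C)C | intermediate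
26 | (5'S,6E,6'E)-4,5'-retro-β,β-carotene, all-E chain (CNP0257724.1) | CC1=CCCC(C)(C)\C1=C/C=C(C)/C=C/C=C(C)/C=C/C=C/C(C)=C/C=C/C(C)=C/C=C1\[C@@H](C)CCCC1(C)C | target

**Step count.** Total: 13 steps. Longest linear sequence: 7 steps (steps 1, 2, 3, 7, 8, 9, 13; the branch through steps 4, 5, 6, 7, 8, 9, 13 is equally long).

**Steps most likely to fail**

1. Step 12. What may go wrong: ionisation of the polyenylic alcohol under acid with capture of the delocalised cation at carbons other than C14, or proton-induced isomerisation and oligomerisation of the retro polyene. The fallback replaces the olefination at C14=C15 by a neutral sp2–sp2 union at C15–C15'; it sets out from 22 and 16 and comes back at 26, so that steps 9, 12 and 13 are not needed. Alcohol 22 is oxidised (MnO2, CH2Cl2) to (2E,4E,6E,8E)-2,6-dimethyl-8-(2,6,6-trimethylcyclohex-2-en-1-ylidene)octa-2,4,6-trienal F1. Takai iodo-olefination (CrCl2, CHI3, THF, 0 °C) then gives (6E)-6-[(2E,4E,6E,8E)-9-iodo-3,7-dimethylnona-2,4,6,8-tetraen-1-ylidene]-1,5,5-trimethylcyclohex-1-ene F2. Aldehyde 16 is converted by the tin variant of the Takai reaction (CrCl2, Bu3SnCHBr2, LiI, DMF, rt) into tributyl{(1E,3E,5E,7E,9E)-3,7-dimethyl-9-[(6S)-2,2,6-trimethylcyclohexylidene]nona-1,3,5,7-tetraen-1-yl}stannane F3. Stille coupling of F2 with F3 (PdCl2(MeCN)2, DMF, rt, dark) should give 26 directly.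

2. Step 6. What may go wrong: incomplete transfer of the alkenyl group from aluminium to boron, competing methyl transfer and protodemetalation on work-up, so that the boronate is formed in low amount or cannot be freed from the des-boryl triene. The fallback separates carbometalation and borylation through an isolable halide; it sets out from 12 and comes back at 14. Dienynol 12 is carboaluminated as in step 6 (AlMe3, Cp2ZrCl2, CH2Cl2) but quenched with I2 (THF, −30 °C) to give (2E,4E,6E)-7-iodo-2,6-dimethylhepta-2,4,6-trien-1-ol F4, which can be purified. Miyaura borylation of F4 (B2pin2, PdCl2(PPh3)2, PPh3, KOPh, toluene, 50 °C) should then give 14 with retention of the E geometry.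

3. Step 9. What may go wrong: slow attack of the stabilised ylide on the α-methyl-branched polyenal, with a second homologation of the more reactive product enal. The fallback is a two-step homologation through a nitrile; it sets out from 16 and comes back at 18. Horner–Wadsworth–Emmons reaction of 16 with diethyl cyanomethylphosphonate (NaH, THF, 0 °C) should give (2E,4E,6E,8E,10E)-4,8-dimethyl-10-[(6S)-2,2,6-trimethylcyclohexylidene]deca-2,4,6,8-tetraenenitrile F5. Reduction with i-Bu2AlH (toluene, −78 °C) and hydrolysis of the aldimine on wet silica should then give 18.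

Further compounds
F1 | step 12 | (2E,4E,6E,8E)-2,6-dimethyl-8-(2,6,6-trimethylcyclohex-2-en-1-ylidene)octa-2,4,6-trienal | CC1=CCCC(C)(C)\C1=C/C=C(C)/C=C/C=C(C)/C=O
F2 | step 12 | (6E)-6-[(2E,4E,6E,8E)-9-iodo-3,7-dimethylnona-2,4,6,8-tetraen-1-ylidene]-1,5,5-trimethylcyclohex-1-ene | CC1=CCCC(C)(C)\C1=C/C=C(C)/C=C/C=C(C)/C=C/I
F3 | step 12 | tributyl{(1E,3E,5E,7E,9E)-3,7-dimethyl-9-[(6S)-2,2,6-trimethylcyclohexylidene]nona-1,3,5,7-tetraen-1-yl}stannane | CCCC[Sn](CCCC)(CCCC)/C=C/C(C)=C/C=C/C(C)=C/C=C1\[C@@H](C)CCCC1(C)C
F4 | step 6 | (2E,4E,6E)-7-iodo-2,6-dimethylhepta-2,4,6-trien-1-ol | OC/C(C)=C/C=C/C(C)=C/I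
F5 | step 9 | (2E,4E,6E,8E,10E)-4,8-dimethyl-10-[(6S)-2,2,6-trimethylcyclohexylidene]deca-2,4,6,8-tetraenenitrile | N#C/C=C/C(C)=C/C=C/C(C)=C/C=C1\[C@@H](C)CCCC1(C)C
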